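At early times D goes two ways at once, with L into X and Q and with G into J, and the chain length depends on how much of D takes the first way.

| flask | D | L | G | remark | time |
|---|---|---|---|---|---|
| Tuesday's | 0.20 M | 0.52 equiv | 0.060 M | run made earlier |  |
| Thursday's | 0.20 M | 0.74 equiv | 0.060 M | run made earlier |  |
| summer | 0.20 M | 1.00 equiv | 0.0600 M |  | 3.0 min |
| autumn | 0.20 M | 0.980 equiv | 0.0600 M |  | 3.0 min |

| run | time / s | X / % | D / % |
|---|---|---|---|
| Tuesday's | 10.0 | 8 | 87 |
| Tuesday's | 12.0 | 7 | 87 |
| Tuesday's | 20.0 | 13 | 80 |
| Tuesday's | 30.0 | 16 | 72 |
| Tuesday's | 50.0 | 22 | 65 |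
| Tuesday's | 90.0 | 24 | 50 |
| Thursday's | 15.0 | 12 | 83 |
| Thursday's | 30.0 | 23 | 70 |
| Thursday's | 50.0 | 27 | 57 |
| Thursday's | 60.0 | 31 | 53 |
| Thursday's | 80.0 | 42 | 44 |
| Thursday's | 90.0 | 41 | 44 |

(scatter of a reading: 1.5 percentage points)

- each molecule carries two end groups: a chain counts once for every two ends that are left, dead ends included; the units are half of the end groups of the two monomers charged
- on the list of suspects stand: D + L <-> X + Q; D + G -> J

- which of the two ends with the longer chains by the average number of monomer units in a chain (unreacted monomers counted as chains of one) ("neither" if they lie within 10 %) (summer / autumn / neither)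
- average number of monomer units in a chain (unreacted monomers counted as chains of one) at the end, summer
- average number of monomer units in a chain (unreacted monomers counted as chains of one) at the end, autumn

A link X uses two ends and a cap J uses none. With r the equivalents of L and x the X in parts of the D charged, the chain length is therefore (1+r)/(1+r−2x).

Thursday's run at 30.0 s holds X 23 % and D 70 %. Divided by the mean c_D and c_L of that stretch, this reads the link constant as 0.0722 M⁻¹ s⁻¹. The balances at 90.0 s leave J at 20.5 % on average in the two runs, which reads the cap constant, more loosely, as 0.0785 M⁻¹ s⁻¹.

At summer's charge the ladder of half-lives of D starts with the link at 48.0 s. The cap is slower at 147 s, and the asked 180 s lies beyond both. The link share, the part of the D reacting at the charge that goes to X, is 75.4 %.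

The reckoning here keeps this share through the run, lets c_L and c_G fall in step with c_D, and leaves out the way back. It leaves 22.5 % of D in summer, so x is 58.4 % and the chain length 2.41. Autumn gives 2.41, so by this estimate the two lie within 10 % and the answer is neither.

The forecast also says neither, but with lower lengths: 2.2 for summer and 2.18 for autumn. In its words, “Both chain lengths come out near 2.2, so they lie within 10 %.”

The flask gives neither, with 2.55 in summer and 2.54 in autumn.

    D + L ⇌ X + Q (K = 17.0, k = 0.0690 M⁻¹ s⁻¹)
    D + G → J (k = 0.0830 M⁻¹ s⁻¹)

The link share of 75.4 % is a reading for summer's charge, and at that charge the forward link gives D a half-life of 0.84 min and the cap one of 2.3 min. At the asked time of summer X stands at 60.8 % and J at 21.0 %. On a neighbour of autumn with 0.12 M of D, the same equivalents of L and the same c_G, the link share falls to 64.3 %, which gives a chain length of 1.84. That flask computes to 1.96, with X at 48.6 %.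

Readings and results were generated by integration for an exercise, noise included.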